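**Plan**

1. Retrosynthesis (germacrane numbering: ring C1–C10, lactone C11–C13, C14 = CH2OAc on C10, C15 = CH2O‑acyl on C4): cut the C15–O acyl bond, then the ring bond C6–C7, then the butenolide (C7=C11 and the C8–O–C12 ester), then C1=C10, then C2–C3 and C4–C5.
2. Enabling feature: C6 is allylic to C4=C5, and C7–C11(=C13H2)–C12=O of the five‑membered lactone is the transposed form of an acrylate allyl sulfone C7=C11–C13H2–SO2Ph. One radical SH2′ event can therefore close the ten‑membered carbocycle, unveil the exo‑methylene and set C7; the ring‑cis C1=C10 olefin and the flat butenolide pre‑fold the chain.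
3. Forward: fragment 1 (C1–C6 + C15) by vinyllithium addition and Johnson–Claisen rearrangement; fragment 2 (C7–C10 + C14) is (S)‑5‑vinylbutyrolactone; an aldol condensation joins C1 to C10. Lactone reduction, acetylation, acylation and ring‑closing metathesis give the five‑membered butenolide first; the ten‑membered ring closes in step 15; the C15 ester goes on last.
4. Stereochemistry: C8 comes from (S)‑5‑(hydroxymethyl)butyrolactone (chiral pool); C7 is set trans to C8 in the ring closure; the C4=C5 geometry comes from the chair Claisen transition state and the C1=C10 geometry from E‑selective elimination on the lactone template.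

Key step: step 15

Remark on the chemistry: the target is read as the 7R,8S trans‑fused 12,8‑olide with C1=C10 cis and C4=C5 trans inside the ring (CIP 1(10)E,4Z); compounds 1, 2, 4, 9, 17, 18 and 26 are taken as commercial.

**Route**

Step 1
Reactants: 1 2,3‑dibromopropene; 2 4‑methoxybenzyl alcohol
Product: 3 1‑{[(2‑bromoprop‑2‑en‑1‑yl)oxy]methyl}‑4‑methoxybenzene
Conditions: NaH, THF, 0 °C; then 1, Bu4NI (cat.), rt
Reagents that add atoms: none
Why: Williamson ether synthesis; the alkoxide should displace only the allylic bromide (SN2), the vinylic bromide being inert.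

Step 2
Reactants: 3 1‑{[(2‑bromoprop‑2‑en‑1‑yl)oxy]methyl}‑4‑methoxybenzene; 4 (tert‑butyldimethylsilyloxy)acetaldehyde
Product: 6 rac‑1‑[(tert‑butyldimethylsilyl)oxy]‑3‑{[(4‑methoxybenzyl)oxy]methyl}but‑3‑en‑2‑ol, via 2‑lithioallyl 4‑methoxybenzyl ether 5 (not isolated)
Conditions: t‑BuLi (2.1 equiv), Et2O, −78 °C; then 4, −78 °C; then H2O
Reagents that add atoms: tert‑butyllithium, [Li]C(C)(C)C (adds lithium to intermediate 5 only; no atom of it remains in 6)
Why: bromine–lithium exchange followed by 1,2‑addition of the vinyllithium to the aldehyde; the new carbinol centre is racemic and is consumed in step 3.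

Step 3
Reactants: 6 rac‑1‑[(tert‑butyldimethylsilyl)oxy]‑3‑{[(4‑methoxybenzyl)oxy]methyl}but‑3‑en‑2‑ol
Product: 7 ethyl (4Z)‑6‑[(tert‑butyldimethylsilyl)oxy]‑4‑{[(4‑methoxybenzyl)oxy]methyl}hex‑4‑enoate
Conditions: MeC(OEt)3 (6 equiv), EtCO2H (0.1 equiv), 140 °C, EtOH distilled off
Reagents that add atoms: triethyl orthoacetate, CC(OCC)(OCC)OCC
Why: Johnson–Claisen rearrangement; in the chair transition state the CH2OTBS group on the carbinol carbon sits equatorial, so C6 should end up trans to the new C3 chain and cis to CH2OPMB (CIP Z), which is the C4=C5 geometry of the target.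

Step 4
Reactants: 7 ethyl (4Z)‑6‑[(tert‑butyldimethylsilyl)oxy]‑4‑{[(4‑methoxybenzyl)oxy]methyl}hex‑4‑enoate
Product: 8 (4Z)‑6‑[(tert‑butyldimethylsilyl)oxy]‑4‑{[(4‑methoxybenzyl)oxy]methyl}hex‑4‑enal
Conditions: i‑Bu2AlH (1.05 equiv), CH2Cl2, −78 °C; MeOH, aq. potassium sodium tartrate
Reagents that add atoms: none
Why: partial reduction of the ester; the tetrahedral aluminium hemiacetal is stable at −78 °C and should release the aldehyde only on work‑up.

Step 5
Reactants: 9 (S)‑5‑(hydroxymethyl)dihydrofuran‑2(3H)‑one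
Product: 10 (2S)‑5‑oxotetrahydrofuran‑2‑carbaldehyde
Conditions: (COCl)2, DMSO, CH2Cl2, −78 °C; Et3N, −78 → −20 °C; used crude
Reagents that add atoms: none
Why: Swern oxidation of the primary alcohol; low temperature and non‑aqueous handling should keep the α‑alkoxy aldehyde from hydrating or epimerising at C8.

Step 6
Reactants: 10 (2S)‑5‑oxotetrahydrofuran‑2‑carbaldehyde
Product: 11 (5S)‑5‑vinyldihydrofuran‑2(3H)‑one
Conditions: Ph3PCH3Br, KN(SiMe3)2, THF, 0 °C; then 10, −78 → 0 °C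
Reagents that add atoms: methyltriphenylphosphonium bromide, C[P+](c1ccccc1)(c1ccccc1)c1ccccc1.[Br-]
Why: Wittig methylenation; addition of the aldehyde to the ylide at low temperature should outrun enolisation, so the S configuration at C8 is kept.

Step 7
Reactants: 11 (5S)‑5‑vinyldihydrofuran‑2(3H)‑one; 8 (4Z)‑6‑[(tert‑butyldimethylsilyl)oxy]‑4‑{[(4‑methoxybenzyl)oxy]methyl}hex‑4‑enal
Product: 14 (3E,5S)‑3‑[(4Z)‑6‑[(tert‑butyldimethylsilyl)oxy]‑4‑{[(4‑methoxybenzyl)oxy]methyl}hex‑4‑en‑1‑ylidene]‑5‑vinyldihydrofuran‑2(3H)‑one, via aldol adduct 12 (not isolated), via aldol mesylate 13 (not isolated)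
Conditions: LiN(i‑Pr)2 (1.05 equiv), THF, −78 °C; 8; then MsCl (1.3 equiv), −78 → 0 °C; then DBU (3 equiv), rt
Reagents that add atoms: methanesulfonyl chloride, CS(=O)(=O)Cl (adds the mesyl group of intermediate 13 only; no atom of it remains in 14)
Why: aldol addition of the lactone lithium enolate, O‑mesylation of the lithium aldolate and E1cB elimination; the E‑alkylidene lactone (chain anti to the lactone C=O, C2 cis to C9) is the kinetically and thermodynamically preferred isomer, which is the C1=C10 geometry of the target, and C8 is not touched.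

Step 8
Reactants: 14 (3E,5S)‑3‑[(4Z)‑6‑[(tert‑butyldimethylsilyl)oxy]‑4‑{[(4‑methoxybenzyl)oxy]methyl}hex‑4‑en‑1‑ylidene]‑5‑vinyldihydrofuran‑2(3H)‑one
Product: 15 (3S,5E,9Z)‑11‑[(tert‑butyldimethylsilyl)oxy]‑5‑(hydroxymethyl)‑9‑{[(4‑methoxybenzyl)oxy]methyl}undeca‑1,5,9‑trien‑3‑ol
Conditions: i‑Bu2AlH (4.5 equiv), CH2Cl2, −78 → 0 °C; aq. potassium sodium tartrate
Reagents that add atoms: none
Why: 1,2‑reduction of the conjugated lactone to the allylic 1,4‑diol; the olefin geometry fixed on the lactone template should be retained after ring opening.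

Step 9
Reactants: 15 (3S,5E,9Z)‑11‑[(tert‑butyldimethylsilyl)oxy]‑5‑(hydroxymethyl)‑9‑{[(4‑methoxybenzyl)oxy]methyl}undeca‑1,5,9‑trien‑3‑ol
Product: 16 (3S,5E,9Z)‑5‑(acetoxymethyl)‑11‑[(tert‑butyldimethylsilyl)oxy]‑9‑{[(4‑methoxybenzyl)oxy]methyl}undeca‑1,5,9‑trien‑3‑ol
Conditions: AcCl (1.1 equiv), 2,4,6‑collidine (2 equiv), CH2Cl2, −78 °C
Reagents that add atoms: acetyl chloride, CC(=O)Cl
Why: sterically controlled primary‑selective acetylation; the secondary allylic C8–OH should stay free.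

Step 10
Reactants: 17 2‑(bromomethyl)acrylic acid; 18 sodium benzenesulfinate
Product: 19 2‑[(phenylsulfonyl)methyl]acrylic acid
Conditions: MeOH, reflux
Reagents that add atoms: none
Why: S‑alkylation of the sulfinate by the allylic bromide; SN2 and SN2′ attack give the same product.

Step 11
Reactants: 16 (3S,5E,9Z)‑5‑(acetoxymethyl)‑11‑[(tert‑butyldimethylsilyl)oxy]‑9‑{[(4‑methoxybenzyl)oxy]methyl}undeca‑1,5,9‑trien‑3‑ol; 19 2‑[(phenylsulfonyl)methyl]acrylic acid
Product: 20 (3S,5E,9Z)‑5‑(acetoxymethyl)‑11‑[(tert‑butyldimethylsilyl)oxy]‑9‑{[(4‑methoxybenzyl)oxy]methyl}undeca‑1,5,9‑trien‑3‑yl 2‑[(phenylsulfonyl)methyl]acrylate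
Conditions: EDC·HCl (1.5 equiv), DMAP (0.1 equiv), CH2Cl2, 0 °C → rt
Reagents that add atoms: none
Why: Steglich esterification; the C8–O bond is not broken, so the configuration is retained.

Step 12
Reactants: 20 (3S,5E,9Z)‑5‑(acetoxymethyl)‑11‑[(tert‑butyldimethylsilyl)oxy]‑9‑{[(4‑methoxybenzyl)oxy]methyl}undeca‑1,5,9‑trien‑3‑yl 2‑[(phenylsulfonyl)methyl]acrylate
Product: 21 (5S)‑5‑[(2E,6Z)‑2‑(acetoxymethyl)‑8‑[(tert‑butyldimethylsilyl)oxy]‑6‑{[(4‑methoxybenzyl)oxy]methyl}octa‑2,6‑dien‑1‑yl]‑3‑[(phenylsulfonyl)methyl]furan‑2(5H)‑one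
Conditions: RuCl2(=CHPh)(H2IMes)(PCy3) (second‑generation Grubbs catalyst, 5 mol %), toluene, 80 °C, 0.005 M
Reagents that add atoms: none
Why: ring‑closing metathesis of the monosubstituted vinyl group with the 1,1‑disubstituted acrylate closes the five‑membered butenolide, as known for α‑substituted acrylates of allylic alcohols; the two trisubstituted chain olefins are too hindered to compete.

Step 13
Reactants: 21 (5S)‑5‑[(2E,6Z)‑2‑(acetoxymethyl)‑8‑[(tert‑butyldimethylsilyl)oxy]‑6‑{[(4‑methoxybenzyl)oxy]methyl}octa‑2,6‑dien‑1‑yl]‑3‑[(phenylsulfonyl)methyl]furan‑2(5H)‑one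
Product: 22 (5S)‑5‑[(2E,6Z)‑2‑(acetoxymethyl)‑8‑hydroxy‑6‑{[(4‑methoxybenzyl)oxy]methyl}octa‑2,6‑dien‑1‑yl]‑3‑[(phenylsulfonyl)methyl]furan‑2(5H)‑one
Conditions: HF·pyridine, pyridine, THF, 0 °C → rt
Reagents that add atoms: none
Why: fluoride‑driven desilylation of the primary TBS ether; acetate, PMB ether and butenolide should be stable.

Step 14
Reactants: 22 (5S)‑5‑[(2E,6Z)‑2‑(acetoxymethyl)‑8‑hydroxy‑6‑{[(4‑methoxybenzyl)oxy]methyl}octa‑2,6‑dien‑1‑yl]‑3‑[(phenylsulfonyl)methyl]furan‑2(5H)‑one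
Product: 23 (5S)‑5‑[(2E,6Z)‑2‑(acetoxymethyl)‑8‑bromo‑6‑{[(4‑methoxybenzyl)oxy]methyl}octa‑2,6‑dien‑1‑yl]‑3‑[(phenylsulfonyl)methyl]furan‑2(5H)‑one
Conditions: NBS, Me2S, CH2Cl2, −20 → 0 °C
Reagents that add atoms: N‑bromosuccinimide, O=C1CCC(=O)N1Br
Why: Corey–Kim bromination; bromide displaces the alkoxysulfonium group by SN2 at the primary allylic carbon, without allylic transposition or change of olefin geometry and without a nucleophilic phosphine that could attack the allyl sulfone.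

Step 15
Reactants: 23 (5S)‑5‑[(2E,6Z)‑2‑(acetoxymethyl)‑8‑bromo‑6‑{[(4‑methoxybenzyl)oxy]methyl}octa‑2,6‑dien‑1‑yl]‑3‑[(phenylsulfonyl)methyl]furan‑2(5H)‑one
Product: 24 (7R,8S)‑14‑acetoxy‑15‑[(4‑methoxybenzyl)oxy]germacra‑1(10)E,4Z,11(13)‑trien‑12,8‑olide
Conditions: (Bu3Sn)2 (1.5 equiv), hν (sunlamp, Pyrex), benzene, 0.002 M, 15–20 °C
Reagents that add atoms: none
Why: Proposed new method: Bu3Sn• from photolysis of the ditin abstracts bromine from the primary allylic bromide, the C4–C5–C6 allyl radical adds through its unsubstituted terminus C6 to C7 (the acrylate β‑carbon of the 3‑(phenylsulfonylmethyl)butenolide), and the C11 radical expels PhSO2• by β‑scission, which creates the C11=C13 exo‑methylene and carries the chain by attack on the ditin; the closest known reaction types are ditin‑mediated radical allylation of halides with allyl sulfones (SH2′) and allyl‑radical macrocyclisation onto enoates, which have not been combined in a ring closure of this size. The ten‑membered ring closes in the 10‑exo‑trig mode with respect to C7=C11 (C11 stays outside the new ring); closure through the other allyl terminus C4 would be 8‑exo and would build a quaternary centre, so attack through C6 should prevail. C7 is the only new stereocentre and is controlled by C8: the C6–C7 bond should form on the butenolide face opposite to the C8–C9 bond, because syn attack would eclipse C6 with C9 and lead to the more strained cis‑fused bicycle, and this gives the 7R,8S trans lactone. The step needs chemoselective halogen abstraction (the allylic C–Br bond reacts with Bu3Sn• far faster than the hindered trisubstituted enoate adds it), the absence of a hydrogen donor (so the stabilised radical can only cyclise) and retention of the C4=C5 geometry, which the low temperature should secure because rotation about C4–C5 in the allyl radical has the higher barrier; high dilution suppresses dimerisation. The ring‑cis C1=C10 olefin and the planar butenolide leave only six rotatable bonds in the tether and bring C6 close to C7.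

Step 16
Reactants: 24 (7R,8S)‑14‑acetoxy‑15‑[(4‑methoxybenzyl)oxy]germacra‑1(10)E,4Z,11(13)‑trien‑12,8‑olide
Product: 25 (7R,8S)‑14‑acetoxy‑15‑hydroxygermacra‑1(10)E,4Z,11(13)‑trien‑12,8‑olide
Conditions: DDQ (1.3 equiv), CH2Cl2/pH 7 phosphate buffer (10:1), 0 °C
Reagents that add atoms: none
Why: oxidative PMB ether cleavage (benzylic hydride abstraction, hydrolysis of the oxocarbenium ion); the buffer should protect the acid‑sensitive cyclodecadiene from transannular cyclisation.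

Step 17
Reactants: 26 ethyl 2‑(hydroxymethyl)acrylate
Product: 27 ethyl 2‑{[(tert‑butyldimethylsilyl)oxy]methyl}acrylate
Conditions: TBSCl, imidazole, CH2Cl2, 0 °C → rt
Reagents that add atoms: tert‑butyldimethylsilyl chloride, CC(C)(C)[Si](C)(C)Cl
Why: standard silylation of a primary alcohol.

Step 18
Reactants: 27 ethyl 2‑{[(tert‑butyldimethylsilyl)oxy]methyl}acrylate
Product: 28 2‑{[(tert‑butyldimethylsilyl)oxy]methyl}acrylic acid
Conditions: LiOH·H2O, THF/H2O (3:1), 0 °C; then 1 M HCl to pH 4, 0 °C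
Reagents that add atoms: lithium hydroxide, [Li+].[OH-]
Why: saponification of the ethyl ester; the primary TBS ether should survive cold aqueous base and brief mild acid.

Step 19
Reactants: 25 (7R,8S)‑14‑acetoxy‑15‑hydroxygermacra‑1(10)E,4Z,11(13)‑trien‑12,8‑olide; 28 2‑{[(tert‑butyldimethylsilyl)oxy]methyl}acrylic acid
Product: 29 (7R,8S)‑14‑acetoxy‑15‑[(2‑{[(tert‑butyldimethylsilyl)oxy]methyl}acryloyl)oxy]germacra‑1(10)E,4Z,11(13)‑trien‑12,8‑olide
Conditions: EDC·HCl (1.5 equiv), DMAP (0.2 equiv), CH2Cl2, 0 °C → rt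
Reagents that add atoms: none
Why: Steglich esterification of the primary allylic alcohol under non‑acidic conditions that the α‑methylene lactone and the diene should tolerate.

Step 20
Reactants: 29 (7R,8S)‑14‑acetoxy‑15‑[(2‑{[(tert‑butyldimethylsilyl)oxy]methyl}acryloyl)oxy]germacra‑1(10)E,4Z,11(13)‑trien‑12,8‑olide
Product: 30 (7R,8S)‑14‑acetoxy‑15‑{[2‑(hydroxymethyl)acryloyl]oxy}germacra‑1(10)E,4Z,11(13)‑trien‑12,8‑olide (CNP0126545.1)
Conditions: Et3N·3HF, MeCN, 0 °C → rt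
Reagents that add atoms: none
Why: near‑neutral fluoride desilylation of the primary TBS ether; both esters, the two Michael acceptors and the cyclodecadiene should survive.

**Compound list**

1 | 2,3‑dibromopropene | C=C(Br)CBr | starting material
2 | 4‑methoxybenzyl alcohol | COc1ccc(CO)cc1 | starting material
3 | 1‑{[(2‑bromoprop‑2‑en‑1‑yl)oxy]methyl}‑4‑methoxybenzene | C=C(Br)COCc1ccc(OC)cc1 | intermediate
4 | (tert‑butyldimethylsilyloxy)acetaldehyde | O=CCO[Si](C)(C)C(C)(C)C | starting material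
5 | 2‑lithioallyl 4‑methoxybenzyl ether (not isolated) | [Li]C(=C)COCc1ccc(OC)cc1 | intermediate
6 | rac‑1‑[(tert‑butyldimethylsilyl)oxy]‑3‑{[(4‑methoxybenzyl)oxy]methyl}but‑3‑en‑2‑ol | C=C(COCc1ccc(OC)cc1)C(O)CO[Si](C)(C)C(C)(C)C | intermediate
7 | ethyl (4Z)‑6‑[(tert‑butyldimethylsilyl)oxy]‑4‑{[(4‑methoxybenzyl)oxy]methyl}hex‑4‑enoate | CCOC(=O)CC/C(COCc1ccc(OC)cc1)=C/CO[Si](C)(C)C(C)(C)C | intermediate
8 | (4Z)‑6‑[(tert‑butyldimethylsilyl)oxy]‑4‑{[(4‑methoxybenzyl)oxy]methyl}hex‑4‑enal | O=CCC/C(COCc1ccc(OC)cc1)=C/CO[Si](C)(C)C(C)(C)C | intermediate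
9 | (S)‑5‑(hydroxymethyl)dihydrofuran‑2(3H)‑one | OC[C@@H]1CCC(=O)O1 | starting material
10 | (2S)‑5‑oxotetrahydrofuran‑2‑carbaldehyde | O=C[C@@H]1CCC(=O)O1 | intermediate
11 | (5S)‑5‑vinyldihydrofuran‑2(3H)‑one | C=C[C@@H]1CCC(=O)O1 | intermediate
12 | aldol adduct, (5S)‑3‑(1‑hydroxyalkyl) lactone, present as its lithium alkoxide, mixture at the two new centres (not isolated) | C=C[C@@H]1CC(C(O)CC/C(COCc2ccc(OC)cc2)=C/CO[Si](C)(C)C(C)(C)C)C(=O)O1 | intermediate
13 | aldol mesylate (not isolated) | C=C[C@@H]1CC(C(OS(C)(=O)=O)CC/C(COCc2ccc(OC)cc2)=C/CO[Si](C)(C)C(C)(C)C)C(=O)O1 | intermediate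
14 | (3E,5S)‑3‑[(4Z)‑6‑[(tert‑butyldimethylsilyl)oxy]‑4‑{[(4‑methoxybenzyl)oxy]methyl}hex‑4‑en‑1‑ylidene]‑5‑vinyldihydrofuran‑2(3H)‑one | C=C[C@@H]1C/C(=C\CC/C(COCc2ccc(OC)cc2)=C/CO[Si](C)(C)C(C)(C)C)C(=O)O1 | intermediate
15 | (3S,5E,9Z)‑11‑[(tert‑butyldimethylsilyl)oxy]‑5‑(hydroxymethyl)‑9‑{[(4‑methoxybenzyl)oxy]methyl}undeca‑1,5,9‑trien‑3‑ol | C=C[C@@H](O)C/C(CO)=C\CC/C(COCc1ccc(OC)cc1)=C/CO[Si](C)(C)C(C)(C)C | intermediate
16 | (3S,5E,9Z)‑5‑(acetoxymethyl)‑11‑[(tert‑butyldimethylsilyl)oxy]‑9‑{[(4‑methoxybenzyl)oxy]methyl}undeca‑1,5,9‑trien‑3‑ol | C=C[C@@H](O)C/C(COC(C)=O)=C\CC/C(COCc1ccc(OC)cc1)=C/CO[Si](C)(C)C(C)(C)C | intermediate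
17 | 2‑(bromomethyl)acrylic acid | C=C(CBr)C(=O)O | starting material
18 | sodium benzenesulfinate | [Na+].[O-]S(=O)c1ccccc1 | starting material
19 | 2‑[(phenylsulfonyl)methyl]acrylic acid | C=C(CS(=O)(=O)c1ccccc1)C(=O)O | intermediate
20 | (3S,5E,9Z)‑5‑(acetoxymethyl)‑11‑[(tert‑butyldimethylsilyl)oxy]‑9‑{[(4‑methoxybenzyl)oxy]methyl}undeca‑1,5,9‑trien‑3‑yl 2‑[(phenylsulfonyl)methyl]acrylate | C=C[C@@H](OC(=O)C(=C)CS(=O)(=O)c1ccccc1)C/C(COC(C)=O)=C\CC/C(COCc1ccc(OC)cc1)=C/CO[Si](C)(C)C(C)(C)C | intermediate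
21 | (5S)‑5‑[(2E,6Z)‑2‑(acetoxymethyl)‑8‑[(tert‑butyldimethylsilyl)oxy]‑6‑{[(4‑methoxybenzyl)oxy]methyl}octa‑2,6‑dien‑1‑yl]‑3‑[(phenylsulfonyl)methyl]furan‑2(5H)‑one | O=C1O[C@@H](C/C(COC(C)=O)=C\CC/C(COCc2ccc(OC)cc2)=C/CO[Si](C)(C)C(C)(C)C)C=C1CS(=O)(=O)c1ccccc1 | intermediate
22 | (5S)‑5‑[(2E,6Z)‑2‑(acetoxymethyl)‑8‑hydroxy‑6‑{[(4‑methoxybenzyl)oxy]methyl}octa‑2,6‑dien‑1‑yl]‑3‑[(phenylsulfonyl)methyl]furan‑2(5H)‑one | O=C1O[C@@H](C/C(COC(C)=O)=C\CC/C(COCc2ccc(OC)cc2)=C/CO)C=C1CS(=O)(=O)c1ccccc1 | intermediate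
23 | (5S)‑5‑[(2E,6Z)‑2‑(acetoxymethyl)‑8‑bromo‑6‑{[(4‑methoxybenzyl)oxy]methyl}octa‑2,6‑dien‑1‑yl]‑3‑[(phenylsulfonyl)methyl]furan‑2(5H)‑one | O=C1O[C@@H](C/C(COC(C)=O)=C\CC/C(COCc2ccc(OC)cc2)=C/CBr)C=C1CS(=O)(=O)c1ccccc1 | intermediate
24 | (7R,8S)‑14‑acetoxy‑15‑[(4‑methoxybenzyl)oxy]germacra‑1(10)E,4Z,11(13)‑trien‑12,8‑olide | COc1ccc(COC/C2=C\C[C@@H]3C(=C)C(=O)O[C@H]3C/C(COC(C)=O)=C\CC2)cc1 | intermediate
25 | (7R,8S)‑14‑acetoxy‑15‑hydroxygermacra‑1(10)E,4Z,11(13)‑trien‑12,8‑olide | OC/C1=C\C[C@@H]2C(=C)C(=O)O[C@H]2C/C(COC(C)=O)=C\CC1 | intermediate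
26 | ethyl 2‑(hydroxymethyl)acrylate | C=C(CO)C(=O)OCC | starting material
27 | ethyl 2‑{[(tert‑butyldimethylsilyl)oxy]methyl}acrylate | C=C(CO[Si](C)(C)C(C)(C)C)C(=O)OCC | intermediate
28 | 2‑{[(tert‑butyldimethylsilyl)oxy]methyl}acrylic acid | C=C(CO[Si](C)(C)C(C)(C)C)C(=O)O | intermediate
29 | (7R,8S)‑14‑acetoxy‑15‑[(2‑{[(tert‑butyldimethylsilyl)oxy]methyl}acryloyl)oxy]germacra‑1(10)E,4Z,11(13)‑trien‑12,8‑olide | C=C(CO[Si](C)(C)C(C)(C)C)C(=O)OC/C1=C\C[C@@H]2C(=C)C(=O)O[C@H]2C/C(COC(C)=O)=C\CC1 | intermediate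
30 | (7R,8S)‑14‑acetoxy‑15‑{[2‑(hydroxymethyl)acryloyl]oxy}germacra‑1(10)E,4Z,11(13)‑trien‑12,8‑olide (CNP0126545.1) | C=C(CO)C(=O)OC/C1=C\C[C@@H]2C(=C)C(=O)O[C@H]2C/C(COC(C)=O)=C\CC1 | target

**Step count**

Total steps: 20. Longest linear sequence: 15 steps (steps 1–4, 7–9, 11–16, 19 and 20).

**Steps most likely to fail**

Step 15 (proposed new method). What may go wrong: the stabilised allyl radical may add to C7 too slowly, so that dimerisation, rotation about C4–C5 (loss of the olefin geometry), or addition of Bu3Sn• to the allyl sulfone takes over; attack on the wrong butenolide face would give the cis lactone. The fallback separates ring closure from methylenation and uses known reaction types only. It sets out from 16 and comes back at 24.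
- Acylation of 16 with acryloyl chloride (i‑Pr2NEt, CH2Cl2, −20 °C) would give the acrylate of 16, F1.
- Ring‑closing metathesis (same ruthenium catalyst, CH2Cl2, 40 °C) would give the 3‑unsubstituted butenolide F2.
- HF·pyridine would give the allylic alcohol F3, and NBS/Me2S the allylic bromide F4.
- Tin hydride‑mediated allyl‑radical macrocyclisation (Bu3SnH and AIBN by syringe pump, benzene, 80 °C, 0.002 M; reductive conjugate addition to the butenolide) would give the saturated trans lactone F5.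
- α‑Methylenation: LiN(SiMe3)2 (1.05 equiv, THF, −78 °C; the lactone is several pK units more acidic than the acetate) and dimethylmethyleneiminium iodide would give the Mannich base F6; MeI would give the ammonium iodide F7; NaHCO3 (CH2Cl2/H2O) would eliminate trimethylamine to return 24.

Step 6. What may go wrong: the basic ylide may enolise the α‑alkoxy aldehyde, which erodes the configuration at C8 and causes self‑condensation. The fallback is a Peterson olefination under non‑basic conditions. It sets out from 10 and comes back at 11: addition of Me3SiCH2MgCl/CeCl3 (THF, −78 °C; the organocerium reagent is selective for the aldehyde over the lactone) would give the β‑hydroxysilane F8, and acid‑induced elimination (cat. H2SO4, THF, rt) would give 11.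

Step 7. What may go wrong: retro‑aldol cleavage during in situ mesylation, incomplete elimination, or erosion of the E/Z ratio and deconjugation under DBU. The fallback is a Horner–Wadsworth–Emmons olefination. It sets out from 11 and comes back at 14: LiN(i‑Pr)2 (2.2 equiv) and ClP(O)(OEt)2 (THF, −78 → 0 °C) would give first the ketene acetal phosphate F9 and then, by base‑induced 1,3‑shift of phosphorus from oxygen to carbon, the α‑phosphono lactone F10; olefination of aldehyde 8 (LiCl, DBU, MeCN, rt) would give 14, with the E isomer favoured and separable.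

**Further compounds**

F1 | step 15 | (3S,5E,9Z)‑5‑(acetoxymethyl)‑11‑[(tert‑butyldimethylsilyl)oxy]‑9‑{[(4‑methoxybenzyl)oxy]methyl}undeca‑1,5,9‑trien‑3‑yl acrylate | C=C[C@@H](OC(=O)C=C)C/C(COC(C)=O)=C\CC/C(COCc1ccc(OC)cc1)=C/CO[Si](C)(C)C(C)(C)C
F2 | step 15 | (5S)‑5‑[(2E,6Z)‑2‑(acetoxymethyl)‑8‑[(tert‑butyldimethylsilyl)oxy]‑6‑{[(4‑methoxybenzyl)oxy]methyl}octa‑2,6‑dien‑1‑yl]furan‑2(5H)‑one | O=C1O[C@@H](C/C(COC(C)=O)=C\CC/C(COCc2ccc(OC)cc2)=C/CO[Si](C)(C)C(C)(C)C)C=C1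
F3 | step 15 | (5S)‑5‑[(2E,6Z)‑2‑(acetoxymethyl)‑8‑hydroxy‑6‑{[(4‑methoxybenzyl)oxy]methyl}octa‑2,6‑dien‑1‑yl]furan‑2(5H)‑one | O=C1O[C@@H](C/C(COC(C)=O)=C\CC/C(COCc2ccc(OC)cc2)=C/CO)C=C1
F4 | step 15 | (5S)‑5‑[(2E,6Z)‑2‑(acetoxymethyl)‑8‑bromo‑6‑{[(4‑methoxybenzyl)oxy]methyl}octa‑2,6‑dien‑1‑yl]furan‑2(5H)‑one | O=C1O[C@@H](C/C(COC(C)=O)=C\CC/C(COCc2ccc(OC)cc2)=C/CBr)C=C1
F5 | step 15 | (7R,8S)‑14‑acetoxy‑15‑[(4‑methoxybenzyl)oxy]germacra‑1(10)E,4Z‑dien‑12,8‑olide | COc1ccc(COC/C2=C\C[C@@H]3CC(=O)O[C@H]3C/C(COC(C)=O)=C\CC2)cc1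
F6 | step 15 | (7R,8S)‑14‑acetoxy‑13‑(dimethylamino)‑15‑[(4‑methoxybenzyl)oxy]germacra‑1(10)E,4Z‑dien‑12,8‑olide (mixture at C11) | COc1ccc(COC/C2=C\C[C@@H]3C(CN(C)C)C(=O)O[C@H]3C/C(COC(C)=O)=C\CC2)cc1
F7 | step 15 | trimethylammonium iodide of F6 | COc1ccc(COC/C2=C\C[C@@H]3C(C[N+](C)(C)C)C(=O)O[C@H]3C/C(COC(C)=O)=C\CC2)cc1.[I-]
F8 | step 6 | (5S)‑5‑[1‑hydroxy‑2‑(trimethylsilyl)ethyl]dihydrofuran‑2(3H)‑one (mixture at the carbinol carbon) | C[Si](C)(C)CC(O)[C@@H]1CCC(=O)O1
F9 | step 7 | diethyl (5S)‑5‑vinyl‑4,5‑dihydrofuran‑2‑yl phosphate | C=C[C@@H]1CC=C(OP(=O)(OCC)OCC)O1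
F10 | step 7 | diethyl [(5S)‑2‑oxo‑5‑vinyltetrahydrofuran‑3‑yl]phosphonate (mixture at C3) | C=C[C@@H]1CC(P(=O)(OCC)OCC)C(=O)O1
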